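The numbers of this flask are those of an exercise.

**Dropping time.** Time can leave the reckoning if free E serves as the clock and the fraction of E left is followed, not the product made.

in all of them: time 6.0 min

|  | E | L | remark |
|---|---|---|---|
| beta | 0.020 M (fed, over 5.0 min) | 0.0200 M | all else is in the flask from the start; the feed brings no volume worth counting |
| eta | 0.020 M (in portions, 5, over 5.0 min) | 0.0200 M | first portion at the start, last at 5.0 min |
| zeta | 0.020 M | 0.0200 M | everything together at the start |
| theta | 0.020 M | 0.0200 M (fed, over 5.0 min) | all else is in the flask from the start; the feed brings no volume worth counting |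

- the best flask by share of X in X plus E.E.L; "all alike" if 1.5 percentage points covers them all (beta / eta / zeta / theta / all alike)
- share of X in X plus E.E.L at the end, beta
- share of X in X plus E.E.L at the end, eta
- share of X in X plus E.E.L at the end, zeta
- share of X in X plus E.E.L at the end, theta

- percentages count the E that a species holds: one E.E.L counts as two
- X is meant together with its Q
- a doubled species enters its step squared and goes two at a time
- solid, in amounts per volume of the solution: Q
- run time (beta): 6.0 min

    E + L → E.L (k1 = 2.67 M⁻¹ s⁻¹)
    E.L → X (k2 = 0.0241 s⁻¹)
    E + E.L → E.E.L (k3 = 1.80 M⁻¹ s⁻¹)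
    2 L → L2 (k4 = 0.171 M⁻¹ s⁻¹)
    Q ⇌ X, rate k5*(cs5 - [X]) while solid is left; crystals form when [X] > cs5 (cs5 = 9.3 mM, k5 = 1.03 s⁻¹)

**Even point.** E and L give E.L, which closes to X at 0.0241 s⁻¹ or is caught by a further E at 1.80 M⁻¹ s⁻¹, giving E.E.L. A closure puts one E into X and a capture puts two into E.E.L. So, with E.L steady and 6.69 mM as Eh, the even point, the free E at which both routes take up equal E, the share of X (the selectivity) in the E taken up is Eh/(Eh + [E]).

**Lower bound.** With free E held at its whole charge cA, that share is 25.1 %. With E in from the start, E.L steady and the fraction left falling from one to nothing, summing gives (Eh/cA) ln(1 + cA/Eh) = 46.3 %. This figure is an estimate resting on those conditions and on L lasting, not a firm bound.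

**Upper bound.** In beta, the feed against L as charged holds free E near 1.25 mM, a share of about 84.3 %. In eta, each portion taken to nothing gives 78.4 %. But L has a first half-life of 2.44 min by dimerisation, shorter than the feed, so both figures stand on L lasting, and the bracket does not rank beta against eta.

**The result.** The forecast names beta, with 69 %, 67 %, 58 % and 47 % for beta, eta, zeta and theta, holding that “keeping free E low favours X”, and these stand inside the bracket . The flasks give 67.1 %, 71.7 %, 57.4 % and 47.2 %, also inside it , and the best is eta.

**Still moving.** At 6.00 min, eta holds 30.5 % of its E and 2.24 % of its L. At 60.0 min, L stands at 0 %, E at 27.1 %, and the share at 70.4 %. Theta at 6.00 min holds 3.22 % of its E; from that E left, Eh reckons X at 43.2 % of the charge, and the flask shows 44.4 %. By 60.0 min, theta's share reaches 50.1 %.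

**Richer neighbour.** For theta charged with 0.034 M of E, with 15.4 % left, Eh reckons X at 24.2 % of the charge, a share of 28.6 % in the E taken up. The simulation gives 24.3 % and 29.4 %.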